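(Readings and results stem from a simulated flask for substances that don't exist; the scatter is artificial.)

Slowness is absent late in the cedar run: its target reads 23.4% at 4.00 d and 23.4% at 15.0 d, a difference inside the scatter of 1 percentage point.

| setting | ash | elm | cedar | flask |
|---|---|---|---|---|
| substrate | 1.4 M | 2.2 M | 1 M | 1.0 M |
| reagent | 1.1 M | 1.1 M | 1.7 M | 1.10 M |
| free catalyst | 17 mM | 17 mM | 17 mM | 17 mM |
| second catalyst | 2.2 mM | 2.2 mM | 2.2 mM | 2.2 mM |
| remark | run made earlier | run made earlier | run made earlier |  |
| time |  |  |  | 15 d |

| run | time / d | target / % | uncatalysed product / % |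
|---|---|---|---|
| ash | 2.50 | 18.5 | 44.9 |
| ash | 5.00 | 22.0 | 46.5 |
| ash | 8.00 | 23.0 | 46.4 |
| ash | 10.0 | 23.3 | 48.6 |
| ash | 12.0 | 23.0 | 46.4 |
| ash | 15.0 | 22.6 | 48.1 |
| elm | 1.25 | 9.6 | 32.7 |
| elm | 2.08 | 6.2 | 35.1 |
| elm | 3.00 | 7.9 | 34.9 |
| elm | 5.00 | 5.2 | 35.2 |
| elm | 10.0 | 5.4 | 35.4 |
| elm | 15.0 | 7.0 | 35.4 |
| cedar | 1.25 | 17.9 | 67.2 |
| cedar | 4.00 | 23.4 | 69.9 |
| cedar | 8.00 | 24.1 | 69.2 |
| cedar | 10.0 | 22.9 | 72.4 |
| cedar | 15.0 | 23.4 | 70.2 |

(readings scatter by 1 percentage point)

- the target standing at 15 d, as a percentage of the substrate charged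
- the uncatalysed product standing at 15 d, as a percentage of the substrate charged

The cedar run gives a ladder of three rungs. On the fast rung, the uncatalysed product reads 67.2% by 1.25 d, nearly all of its reading at 15.0 d. On the next rung the target follows, reaching 17.9% at that time, a smaller part of its later reading. On the last rung the cedar readings stand still, and a time of 15 d lies there. The reckoning for the flask takes it to stand still by then as well, so it is a balance, not a rate.

The catalyst charges are the same in ash, elm, cedar and the flask, so they are frozen out of the comparison. The cedar run had more reagent than substrate. Counting one reagent per unit of product, the two readings of the cedar run at 15.0 d give an estimate of the reagent demand, the reagent needed per substrate charged: 93.6%. This reckoning freezes that share, a reading with its scatter.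

| Flask | Demand | Reagent charged |
|---|---|---|
| ash | 1.31 M | 1.1 M |
| elm | 2.06 M | 1.1 M |
| cedar | 0.936 M | 1.7 M |
| flask | 0.936 M | 1.10 M |

Ash and elm charge less reagent than their demand. The flask charges more, so substrate should be its limiting reagent, with 14.9% of the reagent left.

The forecast gives 35% of target, within 28% to 42%, and 55% of uncatalysed product, within 47% to 63%. Its ground is that the ratio of target to uncatalysed product “falls steeply with more substrate and also with more reagent”, and that the flask is low in both.

    substrate + free catalyst → free catalyst + intermediate (k = 0.0230 M⁻¹ min⁻¹)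
    reagent + second catalyst + intermediate → second catalyst + target (k = 1.10 M⁻² min⁻¹)
    substrate + target → side product (k = 5.70 × 10⁻⁴ M⁻¹ min⁻¹)
    substrate + reagent → uncatalysed product (k = 8.60 × 10⁻⁴ M⁻¹ min⁻¹)

The flask gives 33.0% of target and 54.9% of uncatalysed product at 15 d, both within the forecast's ranges. At that time substrate stands at 0% and reagent at 15% of its charge, against the 14.9% reckoned from the demand. With 0.66 M of reagent, the same flask falls short of the demand by 27.6% of the substrate charged. That neighbour ends with reagent at 0% and intermediate at 25.7%.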